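**Retrosynthetic overview**
1. 36 ⇐ 34: the last step forms C6–C7 and closes the ten-membered ring by a photoredox/chromium allylic C–H chloroallylation of the lactol aldehyde (sets C6–Cl and C7–O); the γ-lactone closes in the same flask.
2. 34 ⇐ aldehyde 23 + furan 26: C8–C9 by Felkin–Anh furyl addition; furan → hydroxybutenolide (singlet oxygen) → epoxide → SmI2 gives the C8 carbinol and C17 methyl.
3. 23 ⇐ silyl enol ether 11 + ynal 16: C1–C2 by Mukaiyama aldol (quaternary C1); ketone → C13=C14 → hydroxyl-directed epoxide.
4. 11 ⇐ (R)-carvone 1 (ring A and the only bought stereocentre): Criegee rearrangement, trans methylation, alkylative 1,3-carbonyl transposition, conjugate hydrosilylation.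
5. Ring order: cyclohexane (bought) → oxirane (step 15) → lactol ring from the furan (step 19) → ten-membered ring and γ-lactone together (step 24).

Assumption: the SMILES is taken as the full definition of the target (1S,2R,6S,7R,8R,9R,10S,11R,12S,13S,14R,17R); atom labels C1–C20 below follow the briarane skeleton, and where an E/Z or carbinol mixture is carried the drawn isomer is the major one.

**Step 1**
Reactants: 1 (R)-(−)-carvone
Product: 4 (R)-5-acetoxy-2-methylcyclohex-2-en-1-one, via methoxy hydroperoxide 2 (not isolated), via peracetate 3 (not isolated)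
Conditions: O3, CH2Cl2/MeOH, −78 °C; then Ac2O, Et3N, DMAP, CH2Cl2, 0 °C to rt
Reagents that add atoms: ozone [O-][O+]=O; methanol CO
Why: Ozonolysis in methanol gives the methoxy hydroperoxide, whose peracetate undergoes Criegee rearrangement (the ring carbon migrates to oxygen with retention, acetate then demethylates the dioxacarbenium ion), so the carvone stereocentre becomes the C12–O centre while the electron-poor enone C=C is left alone.

**Step 2**
Reactants: 4 (R)-5-acetoxy-2-methylcyclohex-2-en-1-one
Product: 5 (R)-5-hydroxy-2-methylcyclohex-2-en-1-one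
Conditions: K2CO3 (0.2 equiv), MeOH, 0 °C
Reagents that add atoms: none
Why: Base-catalysed transesterification (methanolysis) at 0 °C frees the alcohol faster than β-elimination to the cresol.

**Step 3**
Reactants: 5 (R)-5-hydroxy-2-methylcyclohex-2-en-1-one
Product: 6 (R)-5-(methoxymethoxy)-2-methylcyclohex-2-en-1-one
Conditions: MeOCH2Cl, i-Pr2NEt, CH2Cl2, 0 °C to rt
Reagents that add atoms: chloromethyl methyl ether COCCl
Why: O-alkylation (MOM protection) with a hindered amine base does not enolise the β-alkoxy ketone.

**Step 4**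
Reactants: 6 (R)-5-(methoxymethoxy)-2-methylcyclohex-2-en-1-one
Product: 8 trans-6-methyl enone (5R,6S), via lithium dienolate 7 (not isolated)
Conditions: LiN(i-Pr)2, THF, −78 °C; MeI, −78 to −40 °C
Reagents that add atoms: iodomethane CI
Why: Kinetic α′-deprotonation and enolate alkylation, with iodomethane approaching anti to the adjacent methoxymethoxy group, gives the trans C11-methyl/C12-oxygen pair of the target.

**Step 5**
Reactants: 8 trans-6-methyl enone
Product: 9 tertiary allylic alcohol carrying CH2OMOM (C9)
Conditions: Bu3SnCH2OCH2OMe, n-BuLi, THF, −78 °C; then 8, −78 °C; NH4Cl (aq)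
Reagents that add atoms: tributyl[(methoxymethoxy)methyl]stannane CCCC[Sn](CCCC)(CCCC)COCOC
Why: Tin–lithium exchange gives the α-alkoxymethyllithium, which adds 1,2 to the enone carbonyl and brings in C9; the new carbinol centre is erased in step 6.

**Step 6**
Reactants: 9 tertiary allylic alcohol
Product: 10 transposed enone (4R,5R)
Conditions: pyridinium chlorochromate (C5H5NH[CrO3Cl]), 4 Å sieves, CH2Cl2, rt
Reagents that add atoms: pyridinium chlorochromate [O-][Cr](=O)(=O)Cl.c1cc[nH+]cc1
Why: Dauben–Babler oxidative 1,3-transposition ([3,3] shift of the allylic chromate ester, then oxidation) moves the carbonyl to C14 and leaves C9 on the enone β-carbon C10.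

**Step 7**
Reactants: 10 transposed enone
Product: 11 dimethylphenylsilyl enol ether (C14=C1)
Conditions: [(Ph3P)CuH]6 (3 mol%), PhMe2SiH (1.5 equiv), toluene, rt
Reagents that add atoms: dimethylphenylsilane C[SiH](C)c1ccccc1
Why: Copper hydride-catalysed 1,4-hydrosilylation delivers hydride to C10 anti to the C11 methyl (held pseudo-axial by A(1,2) strain with the C10 substituent), which sets C10 with C9 cis to the C11 methyl and gives the regiodefined tetrasubstituted enol ether.

**Step 8**
Reactants: 12 4-(trimethylsilyl)but-3-yn-2-one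
Product: 14 (E)-1-chloro-2-methylbut-1-en-3-yne, via silylated chloroenyne 13 (not isolated)
Conditions: ClCH2PPh3Cl, NaN(SiMe3)2, THF, −78 °C to rt; then K2CO3, MeOH, rt (handled as an ether solution)
Reagents that add atoms: (chloromethyl)triphenylphosphonium chloride [Cl-].ClC[P+](c1ccccc1)(c1ccccc1)c1ccccc1
Why: Wittig chloromethylenation of the ynone followed by in-flask methanolysis of the alkynylsilane gives the chloroenyne as an E/Z mixture that is carried on as such, because the geometry is erased in the allyl intermediate of step 24.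

**Step 9**
Reactants: 14 (E)-1-chloro-2-methylbut-1-en-3-yne
Product: 16 (E)-5-chloro-4-methylpent-4-en-2-ynal, via lithium acetylide 15 (not isolated)
Conditions: n-BuLi, THF, −78 °C; DMF; inverse quench into aq. KH2PO4
Reagents that add atoms: N,N-dimethylformamide CN(C)C=O
Why: The terminal alkyne is far more acidic than the chlorovinyl C–H, so selective deprotonation and formylation with DMF gives the ynal.

**Step 10**
Reactants: 11 dimethylphenylsilyl enol ether; 16 (E)-5-chloro-4-methylpent-4-en-2-ynal
Product: 17 aldol adduct (C2 alcohol, C14 ketone)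
Conditions: BF3·OEt2, CH2Cl2, −78 °C
Reagents that add atoms: none
Why: Mukaiyama aldol in which the BF3-bound aldehyde attacks C1 anti to the C10 and C11 substituents (sets quaternary C1), and the open antiperiplanar transition state with the aldehyde hydrogen under the ring and the slim alkynyl group outside sets C2 as in the target.

**Step 11**
Reactants: 17 aldol adduct
Product: 18 C2 acetate
Conditions: Ac2O, pyridine, DMAP, CH2Cl2, 0 °C to rt
Reagents that add atoms: acetic anhydride CC(=O)OC(C)=O
Why: DMAP-catalysed acylation installs the C2 acetate of the target and blocks retro-aldol cleavage.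

**Step 12**
Reactants: 18 C2 acetate
Product: 19 C14 alcohol (epimer mixture)
Conditions: NaBH4, MeOH/CH2Cl2, 0 °C
Reagents that add atoms: none
Why: Borohydride reduction of the only ketone; the C14 carbinol configuration does not matter because it is removed in step 13.

**Step 13**
Reactants: 19 C14 alcohol
Product: 20 cyclohexene (C13=C14)
Conditions: Burgess reagent (MeO2CN–SO2NEt3), toluene, 70 °C
Reagents that add atoms: none
Why: Burgess dehydration (thermal syn-elimination of the sulfamate) can only give the C13=C14 alkene because C1 is quaternary.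

**Step 14**
Reactants: 20 cyclohexene
Product: 21 C9,C12 diol
Conditions: Me2BBr, CH2Cl2, −78 °C; then NaHCO3 (aq), THF
Reagents that add atoms: none
Why: Lewis-acid cleavage of both methoxymethyl acetals by bromodimethylborane at low temperature leaves the acetate, alkyne and alkenes untouched.

**Step 15**
Reactants: 21 C9,C12 diol
Product: 22 epoxy diol (13,14-epoxide)
Conditions: VO(acac)2 (5 mol%), t-BuOOH, CH2Cl2, 0 °C
Reagents that add atoms: tert-butyl hydroperoxide CC(C)(C)OO
Why: Vanadium-catalysed hydroxyl-directed epoxidation, in which the allylic C12 hydroxyl delivers the oxidant to its own face of C13=C14, sets C13 and C14 syn to the C12 oxygen; the electron-poor chloroenyne does not react.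

**Step 16**
Reactants: 22 epoxy diol
Product: 23 C9 aldehyde
Conditions: TEMPO (10 mol%), PhI(OAc)2, CH2Cl2, rt
Reagents that add atoms: none
Why: Oxoammonium (TEMPO) oxidation is selective for the primary C9 alcohol over the secondary C12 alcohol.

**Step 17**
Reactants: 24 3,4-dibromofuran
Product: 26 3-bromo-4-methylfuran, via 3-bromo-4-lithiofuran 25 (not isolated)
Conditions: n-BuLi (1.0 equiv), Et2O, −78 °C; MeI
Reagents that add atoms: iodomethane CI
Why: Single bromine–lithium exchange of the symmetric dibromide followed by methylation.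

**Step 18**
Reactants: 23 C9 aldehyde; 26 3-bromo-4-methylfuran
Product: 27 furyl carbinol (C9,C12 diol)
Conditions: 26 (2.2 equiv), n-BuLi, Et2O, −78 °C; MgBr2·OEt2; then 23, −78 °C; NH4Cl (aq)
Reagents that add atoms: none
Why: Bromine–lithium exchange, transmetalation to magnesium and Felkin–Anh addition to the aldehyde (quaternary C1 as the large group anti to the nucleophile) form C8–C9 and set C9; the Grignard reagent spares the acetate at −78 °C.

**Step 19**
Reactants: 27 furyl carbinol
Product: 29 γ-hydroxybutenolide (lactol), via furan endoperoxide 28 (not isolated)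
Conditions: O2, rose bengal (cat.), i-Pr2NEt, CH2Cl2, −78 °C, visible light (hν)
Reagents that add atoms: oxygen O=O
Why: [4+2] cycloaddition of photogenerated singlet oxygen to the furan and base-induced Kornblum–DeLaMare fragmentation, in which the amine removes the less hindered bridgehead hydrogen (next to the methyl), make C19 the lactone carbonyl and C7 the lactol carbon.

**Step 20**
Reactants: 29 γ-hydroxybutenolide
Product: 30 8,17-epoxy lactol
Conditions: t-BuOOH, DBU, CH2Cl2, 0 °C; work-up at pH 4
Reagents that add atoms: tert-butyl hydroperoxide CC(C)(C)OO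
Why: Weitz–Scheffer nucleophilic epoxidation of the ring-opened formyl acrylate, in which A(1,3) strain puts H9 in the alkene plane and the epoxide oxygen closes on the C8 face anti to C10 (syn to the C9 hydroxyl), sets C8.

**Step 21**
Reactants: 30 8,17-epoxy lactol
Product: 31 8-hydroxy lactol (17R methyl)
Conditions: SmI2 (2.5 equiv), THF/MeOH, −78 °C
Reagents that add atoms: none
Why: SmI2 reduction of the α,β-epoxy lactone cleaves the C17–O bond and keeps the C8 oxygen, and the samarium enolate is protonated anti to the bulky C8 samarium alkoxide, giving the C17 epimer with methyl trans to the C9 branch (also the more stable one).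

**Step 22**
Reactants: 31 8-hydroxy lactol
Product: 33 9,12-diacetate lactol, via pseudo-acid triacetate 32 (not isolated)
Conditions: Ac2O, pyridine, DMAP, CH2Cl2, 0 °C to rt; then H2NNH2·AcOH, DMF, rt
Reagents that add atoms: acetic anhydride CC(=O)OC(C)=O
Why: Acylation of the two secondary alcohols (the tertiary C8 hydroxyl is inert) followed by selective hydrazinolysis of the activated anomeric acetate frees the lactol again.

**Step 23**
Reactants: 33 9,12-diacetate lactol
Product: 34 (3Z)-diene seco-lactol
Conditions: H2 (1 atm), Pd/CaCO3 poisoned with Pb(OAc)2 (Lindlar catalyst), quinoline, EtOAc, rt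
Reagents that add atoms: none
Why: Lindlar semihydrogenation adds H2 syn to the conjugated alkyne and gives the 3Z alkene; vinyl chloride, epoxide and acetates are inert on the poisoned catalyst.

**Step 24**
Reactants: 34 (3Z)-diene seco-lactol
Product: 36 CNP0274383.2, via macrocyclic hydroxy acid 35 (not isolated)
Conditions: 9-mesityl-10-methylacridinium perchlorate (5 mol%), CrCl2 (15 mol%), 4,4′-di-tert-butyl-2,2′-bipyridine (18 mol%), Mg(ClO4)2 (1 equiv), CH2Cl2 (2 mM), 450 nm LEDs, rt; NH4Cl (aq) work-up
Reagents that add atoms: none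
Why: Proposed new method: the excited acridinium oxidises the chlorodiene to its radical cation, which loses a proton only from the C16 methyl (the C2–H is held in the diene plane by A(1,3) strain of the Z-alkene), divalent chromium captures the 2-vinyl-γ-chloroallyl radical at its primary terminus, and the allylchromium (E/Z-equilibrating, so the vinyl chloride geometry is irrelevant) adds through C6 to the aldehyde form of the lactol in a chair transition state (chlorine pseudo-equatorial, hence anti C6–Cl/C7–O) under polar Felkin–Anh control from C8 (C8–O anti to the incoming carbon, the rotamer the C9-side tether can reach), which forms the C6–C7 bond, the ten-membered ring, the exo-methylene and both stereocentres before the C7 alkoxide lactonises onto C19 and the reduced acridine returns trivalent chromium to the divalent state; the closest known reactions are the dual photoredox/chromium allylation of aldehydes through allylic C–H bonds of simple alkenes (intermolecular) and the stoichiometric chromium-mediated γ-chloroallylation of aldehydes with 1,3-dichloropropene, neither shown for a γ-chlorodienyl C–H partner or for a macrocyclisation.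

**Compound list**
1 | (R)-(−)-carvone | O=C1C(C)=CC[C@@H](C(C)=C)C1 | starting material
2 | (5R)-5-(1-hydroperoxy-1-methoxyethyl)-2-methylcyclohex-2-en-1-one (epimers at the peroxy carbon) | O=C1C(C)=CC[C@@H](C(C)(OC)OO)C1 | intermediate (not isolated)
3 | (5R)-5-[1-(acetylperoxy)-1-methoxyethyl]-2-methylcyclohex-2-en-1-one | O=C1C(C)=CC[C@@H](C(C)(OC)OOC(C)=O)C1 | intermediate (not isolated)
4 | (R)-5-acetoxy-2-methylcyclohex-2-en-1-one | O=C1C(C)=CC[C@@H](OC(C)=O)C1 | intermediate
5 | (R)-5-hydroxy-2-methylcyclohex-2-en-1-one | O=C1C(C)=CC[C@@H](O)C1 | intermediate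
6 | (R)-5-(methoxymethoxy)-2-methylcyclohex-2-en-1-one | O=C1C(C)=CC[C@@H](OCOC)C1 | intermediate
7 | lithium (3R)-3-(methoxymethoxy)-6-methylcyclohexa-1,5-dien-1-olate | [Li]OC1=C[C@H](OCOC)CC=C1C | intermediate (not isolated)
8 | (5R,6S)-5-(methoxymethoxy)-2,6-dimethylcyclohex-2-en-1-one (trans) | O=C1C(C)=CC[C@@H](OCOC)[C@@H]1C | intermediate
9 | (1S,5R,6S)-5-(methoxymethoxy)-1-[(methoxymethoxy)methyl]-2,6-dimethylcyclohex-2-en-1-ol | O[C@]1(COCOC)C(C)=CC[C@@H](OCOC)[C@@H]1C | intermediate
10 | (4R,5R)-5-(methoxymethoxy)-3-[(methoxymethoxy)methyl]-2,4-dimethylcyclohex-2-en-1-one | CC1=C(COCOC)[C@@H](C)[C@H](OCOC)CC1=O | intermediate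
11 | {[(3S,4R,5R)-5-(methoxymethoxy)-3-[(methoxymethoxy)methyl]-2,4-dimethylcyclohex-1-en-1-yl]oxy}dimethyl(phenyl)silane | CC1=C(O[Si](C)(C)c2ccccc2)C[C@@H](OCOC)[C@H](C)[C@@H]1COCOC | intermediate
12 | 4-(trimethylsilyl)but-3-yn-2-one | CC(=O)C#C[Si](C)(C)C | starting material
13 | (E)-(4-chloro-3-methylbut-3-en-1-yn-1-yl)trimethylsilane (E drawn, Z also formed) | Cl/C=C(C)/C#C[Si](C)(C)C | intermediate (not isolated)
14 | (E)-1-chloro-2-methylbut-1-en-3-yne (E drawn, Z carried along) | Cl/C=C(C)/C#C | intermediate
15 | lithium (E)-4-chloro-3-methylbut-3-en-1-yn-1-ide | Cl/C=C(C)/C#C[Li] | intermediate (not isolated)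
16 | (E)-5-chloro-4-methylpent-4-en-2-ynal | Cl/C=C(C)/C#CC=O | intermediate
17 | aldol adduct: cyclohexanone (C14=O) with quaternary C1 bearing methyl and the (R)-CH(OH)–C≡C–C(Me)=CHCl chain, C10 CH2OMOM, C11 methyl, C12 OMOM, configured as in the target | Cl/C=C(C)/C#C[C@@H](O)[C@]1(C)[C@H]([C@@H](C)[C@H](OCOC)CC1=O)COCOC | intermediate
18 | C2 acetate of 17 | Cl/C=C(C)/C#C[C@@H](OC(C)=O)[C@]1(C)[C@H]([C@@H](C)[C@H](OCOC)CC1=O)COCOC | intermediate
19 | C14 alcohol of 18 (both C14 epimers) | Cl/C=C(C)/C#C[C@@H](OC(C)=O)[C@]1(C)[C@H]([C@@H](C)[C@H](OCOC)CC1O)COCOC | intermediate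
20 | cyclohexene with C13=C14, C2 acetate, two MOM ethers | Cl/C=C(C)/C#C[C@@H](OC(C)=O)[C@]1(C)[C@H]([C@@H](C)[C@H](OCOC)C=C1)COCOC | intermediate
21 | C9 (primary), C12 (allylic) diol | Cl/C=C(C)/C#C[C@@H](OC(C)=O)[C@]1(C)[C@H]([C@@H](C)[C@H](O)C=C1)CO | intermediate
22 | 13,14-epoxide syn to the C12 hydroxyl, C9 primary alcohol | Cl/C=C(C)/C#C[C@@H](OC(C)=O)[C@]2(C)[C@H]([C@@H](C)[C@H](O)[C@@H]3O[C@@H]32)CO | intermediate
23 | C9 aldehyde of 22 | Cl/C=C(C)/C#C[C@@H](OC(C)=O)[C@]2(C)[C@H]([C@@H](C)[C@H](O)[C@@H]3O[C@@H]32)C=O | intermediate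
24 | 3,4-dibromofuran | Brc1cocc1Br | starting material
25 | 3-bromo-4-lithiofuran | [Li]c1cocc1Br | intermediate (not isolated)
26 | 3-bromo-4-methylfuran | Cc1cocc1Br | intermediate
27 | (9R)-(4-methylfuran-3-yl) carbinol, C12 alcohol free | Cl/C=C(C)/C#C[C@@H](OC(C)=O)[C@]2(C)[C@H]([C@@H](C)[C@H](O)[C@@H]3O[C@@H]32)[C@@H](O)c1cocc1C | intermediate
28 | furan 2,5-endoperoxide of 27 (bridgehead epimers) | Cl/C=C(C)/C#C[C@@H](OC(C)=O)[C@]2(C)[C@H]([C@@H](C)[C@H](O)[C@@H]3O[C@@H]32)[C@@H](O)C1=C(C)C2OOC1O2 | intermediate (not isolated)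
29 | 5-hydroxy-3-methylfuran-2(5H)-one (C19 carbonyl, C7 lactol, C8=C17) attached through C8 to C9 | Cl/C=C(C)/C#C[C@@H](OC(C)=O)[C@]2(C)[C@H]([C@@H](C)[C@H](O)[C@@H]3O[C@@H]32)[C@@H](O)C1=C(C)C(=O)OC1O | intermediate
30 | 8,17-epoxide of 29 (epoxide oxygen syn to the C9 hydroxyl) | Cl/C=C(C)/C#C[C@@H](OC(C)=O)[C@]2(C)[C@H]([C@@H](C)[C@H](O)[C@@H]3O[C@@H]32)[C@@H](O)[C@]12O[C@@]1(C)C(=O)OC2O | intermediate
31 | 8-hydroxy-17-methyl γ-lactol (C7 lactol epimers), C9 and C12 alcohols free | Cl/C=C(C)/C#C[C@@H](OC(C)=O)[C@]2(C)[C@H]([C@@H](C)[C@H](O)[C@@H]3O[C@@H]32)[C@@H](O)[C@]2(O)[C@@H](C)C(=O)OC2O | intermediate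
32 | 9,12-diacetate with the lactol also acetylated | Cl/C=C(C)/C#C[C@@H](OC(C)=O)[C@]2(C)[C@H]([C@@H](C)[C@H](OC(C)=O)[C@@H]3O[C@@H]32)[C@@H](OC(C)=O)[C@]2(O)[C@@H](C)C(=O)OC2OC(C)=O | intermediate (not isolated)
33 | 2,9,12-triacetate with free C7 lactol and free C8 tertiary alcohol, enyne | Cl/C=C(C)/C#C[C@@H](OC(C)=O)[C@]2(C)[C@H]([C@@H](C)[C@H](OC(C)=O)[C@@H]3O[C@@H]32)[C@@H](OC(C)=O)[C@]2(O)[C@@H](C)C(=O)OC2O | intermediate
34 | as 33 with the alkyne reduced to the (3Z)-alkene: (3Z,5E)-6-chloro-5-methyl diene | Cl/C=C(C)/C=C\[C@@H](OC(C)=O)[C@]2(C)[C@H]([C@@H](C)[C@H](OC(C)=O)[C@@H]3O[C@@H]32)[C@@H](OC(C)=O)[C@]2(O)[C@@H](C)C(=O)OC2O | intermediate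
35 | ten-membered 7-hydroxy C19 carboxylic acid (6-chloro, 5(16)-methylene) | C=C1/C=C\[C@@H](OC(C)=O)[C@]2(C)[C@H]([C@@H](C)[C@H](OC(C)=O)[C@@H]3O[C@@H]32)[C@@H](OC(C)=O)[C@](O)([C@@H](C)C(O)=O)[C@@H](O)[C@H]1Cl | intermediate (not isolated)
36 | CNP0274383.2 | C=C1/C=C\[C@@H](OC(C)=O)[C@]2(C)[C@H]([C@@H](C)[C@H](OC(C)=O)[C@@H]3O[C@@H]32)[C@@H](OC(C)=O)[C@]2(O)[C@@H](C)C(=O)O[C@H]2[C@H]1Cl | target

**Step count**
Total: 24 steps. Longest linear sequence: 21 steps (steps 1–7, 10–16, 18–24); the ynal (steps 8–9) and the furan (step 17) are side branches.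

**Three steps most likely to fail, with fallbacks**

Step 24 (the proposed photoredox/chromium macrocyclisation). The risks are competing deprotonation or Z/E isomerisation of the diene radical cation, attack through C16 instead of C6, and the wrong C6/C7 diastereomer. The fallback uses known chemistry and sets out from 34: Me2AlCl (3 equiv), CH2Cl2, −78 to 0 °C, high dilution, a Lewis-acid-promoted intramolecular carbonyl-ene (Prins-type) cyclisation. The aldehyde form of the lactol is attacked by C6 of the trisubstituted chloroalkene, the developing cation at C5 is stabilised by the C3=C4 alkene, and the C16 methyl loses the proton to give the exo-methylene. Aqueous work-up gives the hydroxy acid 35, which lactonises, so the fallback comes back at 36. It makes no new compound (F0).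

Step 10 (Mukaiyama aldol forming the quaternary C1 and C2). The open transition state may give the wrong C2 epimer or a mixture. The fallback sets out from 11. MeLi (THF, −78 °C) cleaves the silyl ether to the lithium enolate F3. Its closed-transition-state aldol with 16 gives mainly the C2-epimeric aldol F4. Dess–Martin periodinane oxidises either epimer to the ynone diketone F5. Zn(BH4)2 (Et2O, −78 °C) then reduces the more reactive side-chain ketone under 1,3-chelation, hydride arriving on the face opposite the C10 branch, which gives the C2 configuration of the target; the fallback comes back at 17.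

Step 7 (copper hydride 1,4-reduction of a tetrasubstituted enone). The enone may be too hindered or the facial selectivity too low. The fallback sets out from 10. Radical hydrogen-atom-transfer reduction with Mn(dpm)3 (cat.), PhSiH3, t-BuOOH, i-PrOH puts hydrogen on C10 anti to the C11 methyl and gives the saturated ketone F1 (C1 epimers, both usable). Thermodynamic silylation (TMSOTf, Et3N, CH2Cl2, rt) gives the more substituted trimethylsilyl enol ether F2. F2 enters the aldol of step 10 with 16 in place of 11, and the fallback comes back at 17.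

**Further compounds**
F1 | step 7 | (3S,4R,5R)-5-(methoxymethoxy)-3-[(methoxymethoxy)methyl]-2,4-dimethylcyclohexan-1-one (C2 epimers) | CC1C(=O)C[C@@H](OCOC)[C@H](C)[C@@H]1COCOC
F2 | step 7 | trimethylsilyl enol ether analogue of 11 | CC1=C(O[Si](C)(C)C)C[C@@H](OCOC)[C@H](C)[C@@H]1COCOC
F3 | step 10 | lithium enolate corresponding to 11 | CC1=C(O[Li])C[C@@H](OCOC)[C@H](C)[C@@H]1COCOC
F4 | step 10 | C2 epimer of 17 | Cl/C=C(C)/C#C[C@H](O)[C@]1(C)[C@H]([C@@H](C)[C@H](OCOC)CC1=O)COCOC
F5 | step 10 | ynone diketone (C2 ketone of 17) | Cl/C=C(C)/C#CC(=O)[C@]1(C)[C@H]([C@@H](C)[C@H](OCOC)CC1=O)COCOC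
F0 | step 24 | none | none
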